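The trione cage is taken apart at C3: C1–C2 and C5–C4 are opened by two Claisen disconnections, leaving a 3,3-dimethylcyclohexanone (ring A: C1, C9, C5, C6, C7, C8) tethered through C10 to a cyclopentane malonate. The cyclopentane (C3–C14–C13–C12–C11) is closed by the key step, a dirhodium carbene 1,5 C–H insertion that forms C3–C11 and fixes C11 in one operation. It exploits the fact that the C11 methylene sits five atoms from C3 across the quaternary C12, which carries no hydrogen. The precursor is a saturated α-diazo methyl ester on a chain hung from C7 of ketal-protected ring A; C7 comes from (S)-limonene.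

Key step: step 11

Atom labels: C1 benzoyl bridgehead, C2 and C4 ketones on C3, C5 geranyl bridgehead, C6, C7, C8 (CMe2), C9 bridging ketone, C10, C11, C12 (CMe2), C13, C14.

The Rh2(PTTL)4 enantiomer matched to the C7 centre for the C11–H bond that leads to 21 is chosen by trial.

Step 1
Reactants: 1 (S)-limonene
Product: 3 (S)-6-oxo-3-(prop-1-en-2-yl)heptanal, via ozonide 2 (not isolated)
Conditions: O3 (Sudan red 7B end-point), CH2Cl2, −78 °C; Me2S, −78 °C to rt
Reagents that add atoms: ozone, [O-][O+]=O
Why: Chemoselective ozonolysis, since the trisubstituted ring alkene is more electron-rich than the 1,1-disubstituted isopropenyl group and is cleaved first, leaving the future C7 centre untouched.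

Step 2
Reactants: 3 (S)-6-oxo-3-(prop-1-en-2-yl)heptanal
Product: 4 (S)-7-hydroxy-5-(prop-1-en-2-yl)heptan-2-one
Conditions: NaBH4 (0.3 equiv), CH2Cl2/EtOH, −78 °C
Reagents that add atoms: none
Why: Chemoselective borohydride reduction, the aldehyde being reduced far faster than the methyl ketone at low temperature.

Step 3
Reactants: 4 (S)-7-hydroxy-5-(prop-1-en-2-yl)heptan-2-one
Product: 8 (S)-8-hydroxy-6-(prop-1-en-2-yl)oct-1-en-3-one, via dilithium alkoxide enolate 5 (not isolated), via Mannich base 6 (not isolated), via trimethylammonium iodide 7 (not isolated)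
Conditions: LDA (2.2 equiv), THF, −78 °C; [CH2=NMe2]I (Eschenmoser's salt), −78 °C to rt; MeI, rt; DBU, 0 °C; aqueous work-up
Reagents that add atoms: dimethylmethyleneammonium iodide, C=[N+](C)C.[I-]
Why: Kinetic deprotonation at the methyl group, Mannich aminomethylation, then quaternisation and Hofmann-type E1cB elimination give the vinyl ketone.

Step 4
Reactants: 8 (S)-8-hydroxy-6-(prop-1-en-2-yl)oct-1-en-3-one
Product: 9 (S)-4-(2-hydroxyethyl)-3-methylcyclohex-2-en-1-one
Conditions: second-generation Grubbs catalyst (H2IMes)(PCy3)Cl2Ru=CHPh (5 mol%), CH2Cl2 (0.01 M), 40 °C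
Reagents that add atoms: none
Why: Ring-closing metathesis between the vinyl ketone and the isopropenyl group closes ring A as a trisubstituted cyclohexenone with loss of ethylene, under neutral conditions that should leave the γ-centre C7 intact.

Step 5
Reactants: 9 (S)-4-(2-hydroxyethyl)-3-methylcyclohex-2-en-1-one
Product: 10 (S)-4-(2-hydroxyethyl)-3,3-dimethylcyclohexan-1-one
Conditions: MeLi (6 equiv), CuI (3 equiv), Et2O, 0 °C; 9, −78 to 0 °C; aq. NH4Cl
Reagents that add atoms: lithium dimethylcuprate, [Li+].C[Cu-]C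
Why: Cuprate 1,4-addition to the β-methyl enone builds the quaternary C8, the first equivalent being spent on the hydroxyl group.

Step 6
Reactants: 10 (S)-4-(2-hydroxyethyl)-3,3-dimethylcyclohexan-1-one
Product: 11 2-[(8S)-7,7-dimethyl-1,4-dioxaspiro[4.5]decan-8-yl]ethan-1-ol
Conditions: HOCH2CH2OH, p-TsOH·H2O (cat.), benzene, reflux (Dean–Stark)
Reagents that add atoms: ethylene glycol, OCCO
Why: Acid-catalysed ketalisation with azeotropic removal of water masks the C9 ketone for the organometallic, carbene and enolate steps that follow.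

Step 7
Reactants: 11 2-[(8S)-7,7-dimethyl-1,4-dioxaspiro[4.5]decan-8-yl]ethan-1-ol
Product: 12 (8S)-8-(2-bromoethyl)-7,7-dimethyl-1,4-dioxaspiro[4.5]decane
Conditions: CBr4, PPh3, imidazole, CH2Cl2, 0 °C
Reagents that add atoms: carbon tetrabromide, BrC(Br)(Br)Br
Why: Appel bromination of the primary alcohol under buffered conditions that spare the ketal.

Step 8
Reactants: 12 (8S)-8-(2-bromoethyl)-7,7-dimethyl-1,4-dioxaspiro[4.5]decane; 13 3-methylbut-2-enal
Product: 16 5-[(8R)-7,7-dimethyl-1,4-dioxaspiro[4.5]decan-8-yl]-3,3-dimethylpentanal, via Grignard reagent 14 (not isolated), via trimethylsilyl enol ether 15 (not isolated)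
Conditions: Mg, THF, 40 °C; CuBr·SMe2 (10 mol%), TMSCl, DMPU, 13, THF, −78 °C; aq. AcOH, THF, 0 °C
Reagents that add atoms: none
Why: Copper-catalysed, chlorosilane-accelerated conjugate addition of the primary Grignard reagent to the β,β-disubstituted enal forms the quaternary C12 by a polar pathway, and mild hydrolysis of the silyl enol ether releases the C14 aldehyde.

Step 9
Reactants: 16 5-[(8R)-7,7-dimethyl-1,4-dioxaspiro[4.5]decan-8-yl]-3,3-dimethylpentanal; 17 methyl acetoacetate
Product: 19 methyl 2-acetyl-7-[(8R)-7,7-dimethyl-1,4-dioxaspiro[4.5]decan-8-yl]-5,5-dimethylheptanoate (both C2 epimers), via alkylidene acetoacetate 18 (not isolated)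
Conditions: piperidine (cat.), AcOH (cat.), H2 (1 atm), Pd/C, MeOH, rt
Reagents that add atoms: none
Why: Reductive alkylation, a Knoevenagel condensation with in situ hydrogenation of the alkylidene acetoacetate, attaches C3 with its acetyl and ester groups and avoids double alkylation.

Step 10
Reactants: 19 methyl 2-acetyl-7-[(8R)-7,7-dimethyl-1,4-dioxaspiro[4.5]decan-8-yl]-5,5-dimethylheptanoate
Product: 20 methyl 2-diazo-7-[(8R)-7,7-dimethyl-1,4-dioxaspiro[4.5]decan-8-yl]-5,5-dimethylheptanoate
Conditions: p-ABSA, DBU, MeCN, 0 °C to rt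
Reagents that add atoms: 4-acetamidobenzenesulfonyl azide, CC(=O)Nc1ccc(cc1)S(=O)(=O)N=[N+]=[N-]
Why: Regitz diazo transfer with deacylation, the acetoacetate enolate capturing the sulfonyl azide and the acetyl group leaving as the N-acetyl sulfonamide.

Step 11
Reactants: 20 methyl 2-diazo-7-[(8R)-7,7-dimethyl-1,4-dioxaspiro[4.5]decan-8-yl]-5,5-dimethylheptanoate
Product: 21 methyl (1R,2S)-2-{[(8S)-7,7-dimethyl-1,4-dioxaspiro[4.5]decan-8-yl]methyl}-3,3-dimethylcyclopentane-1-carboxylate
Conditions: Rh2(PTTL)4, dirhodium tetrakis[N-phthaloyl-tert-leucinate] (2 mol%, as the single enantiomer that gives 21), toluene, −78 to −40 °C, slow addition of 20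
Reagents that add atoms: none
Why: Loss of N2 from 20 on the dirhodium carboxylate gives an electrophilic rhodium carbene at C3, which inserts into one C11–H bond through a concerted three-centre transition state, so that C3–C11 forms with retention at C11. The closest known reaction type is the dirhodium-catalysed 1,5 C–H insertion of α-alkyl α-diazo esters to cyclopentanecarboxylates under bulky chiral phthalimido-carboxylate ligands. The one ring closed is the cyclopentane C3–C14–C13–C12–C11, formed by 1,5-insertion through a six-centre chair-like array that includes the migrating hydrogen. C11 is set by the catalyst, which must choose between the two diastereotopic C11–H bonds against the weak bias of the C7 centre two bonds away; C3 is set in the same transition state but is epimerisable, and either epimer converges at the enolate of step 14. The step needs insertion to outrun the 1,2-hydride shift from C14, which the bulky carboxylates and the low temperature should secure, and it needs the secondary C11–H to be preferred over the six primary C–H bonds of the C12 methyl groups, which the carbene's preference for the more hydridic methylene should secure. The substrate is saturated and its ketone is masked, so cyclopropanation and carbonyl ylide formation are excluded, and the quaternary C12 removes any γ C–H and folds the chain toward closure.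

Step 12
Reactants: 21 methyl (1R,2S)-2-{[(8S)-7,7-dimethyl-1,4-dioxaspiro[4.5]decan-8-yl]methyl}-3,3-dimethylcyclopentane-1-carboxylate
Product: 22 (1R,2S)-2-{[(8S)-7,7-dimethyl-1,4-dioxaspiro[4.5]decan-8-yl]methyl}-3,3-dimethylcyclopentane-1-carboxylic acid
Conditions: LiOH, THF/MeOH/H2O, 50 °C; dilute HCl to pH 4, 0 °C
Reagents that add atoms: lithium hydroxide, [Li+].[OH-]
Why: Saponification of the secondary methyl ester, the ketal being stable to base and to the brief cold acidification.

Step 13
Reactants: 22 (1R,2S)-2-{[(8S)-7,7-dimethyl-1,4-dioxaspiro[4.5]decan-8-yl]methyl}-3,3-dimethylcyclopentane-1-carboxylic acid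
Product: 23 phenyl (1R,2S)-2-{[(8S)-7,7-dimethyl-1,4-dioxaspiro[4.5]decan-8-yl]methyl}-3,3-dimethylcyclopentane-1-carboxylate
Conditions: PhOH, EDC·HCl, DMAP (cat.), CH2Cl2, rt
Reagents that add atoms: phenol, Oc1ccccc1
Why: Steglich esterification installs the aryl ester that later serves as the acyl donor for the cage-closing C1–C2 bond.

Step 14
Reactants: 23 phenyl (1R,2S)-2-{[(8S)-7,7-dimethyl-1,4-dioxaspiro[4.5]decan-8-yl]methyl}-3,3-dimethylcyclopentane-1-carboxylate
Product: 25 1-(pentafluorophenyl) 1-phenyl (1R,2R)-2-{[(8S)-7,7-dimethyl-1,4-dioxaspiro[4.5]decan-8-yl]methyl}-3,3-dimethylcyclopentane-1,1-dicarboxylate, via lithium enolate 24 (not isolated)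
Conditions: LDA, THF, −78 °C; (C6F5O)2CO, −78 °C; aq. NH4Cl
Reagents that add atoms: bis(pentafluorophenyl) carbonate, O=C(Oc1c(F)c(F)c(F)c(F)c1F)Oc1c(F)c(F)c(F)c(F)c1F
Why: C-acylation of the ester enolate makes C3 quaternary, the electrophile approaching anti to the C11 side chain so that the more reactive pentafluorophenyl ester lies trans to C10 (future C4) and the phenyl ester cis (future C2).

Step 15
Reactants: 25 1-(pentafluorophenyl) 1-phenyl (1R,2R)-2-{[(8S)-7,7-dimethyl-1,4-dioxaspiro[4.5]decan-8-yl]methyl}-3,3-dimethylcyclopentane-1,1-dicarboxylate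
Product: 26 1-(pentafluorophenyl) 1-phenyl (1R,2R)-2-{[(1S)-2,2-dimethyl-4-oxocyclohexyl]methyl}-3,3-dimethylcyclopentane-1,1-dicarboxylate
Conditions: 1 M HCl, THF, rt
Reagents that add atoms: water, O
Why: Acid-catalysed ketal hydrolysis frees the C9 ketone while the hindered aryl esters on the quaternary C3 survive.

Step 16
Reactants: 26 1-(pentafluorophenyl) 1-phenyl (1R,2R)-2-{[(1S)-2,2-dimethyl-4-oxocyclohexyl]methyl}-3,3-dimethylcyclopentane-1,1-dicarboxylate
Product: 27 bicyclic β-diketone in which C5 of ring A is joined through the new C4 ketone to C3 (bicyclo[4.3.1]decanedione fused to the cyclopentane), C3 keeping the phenyl ester and C1 still CH2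
Conditions: 26 added to LiHMDS (2.1 equiv), THF (0.005 M), −78 to −20 °C; aq. NH4Cl
Reagents that add atoms: none
Why: Intramolecular crossed Claisen condensation in which the kinetic enolate at the less hindered C5 attacks the pentafluorophenyl ester and closes the seven-membered ring by the C5–C4 bond, deprotonation of the resulting β-diketone making the step irreversible and the bridged ring fixing C5.

Step 17
Reactants: 27 bicyclic β-diketone phenyl ester; 28 geranyl bromide
Product: 29 C5-geranyl derivative of 27, the (2E)-3,7-dimethylocta-2,6-dienyl group on the outer face of C5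
Conditions: K2CO3, acetone, 50 °C
Reagents that add atoms: none
Why: C-alkylation of the β-diketone by SN2 at the primary allylic bromide keeps the E geometry and makes C5 quaternary, the bridged bicycle leaving only the outer face open.

Step 18
Reactants: 29 C5-geranyl bicyclic diketone phenyl ester
Product: 30 cage trione, the target lacking the C1 benzoyl group (C1–H)
Conditions: KHMDS (1.2 equiv), THF, −78 to 0 °C; aq. NH4Cl at 0 °C
Reagents that add atoms: none
Why: Second intramolecular Claisen condensation in which C1, now the only enolisable position, attacks the phenyl ester held above ring A to form C1–C2 and close the cage, the poorly nucleophilic phenoxide being unlikely to reopen the non-enolisable trione and the cage fixing C1.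

Step 19
Reactants: 30 cage trione; 31 benzoyl chloride
Product: 33 CNP0168637.1, via bridgehead lithium enolate 32 (not isolated)
Conditions: LiTMP, THF, −78 °C; 31, −78 °C
Reagents that add atoms: none
Why: Bridgehead deprotonation of the only remaining α-hydrogen (C1–H, between the C2 and C9 ketones) with a hindered, non-reducing amide and C-acylation of the localised carbanion, a known way to substitute bridgeheads of bicyclic polyketones, with the cage enforcing retention at C1.

Compound list

1 | (S)-limonene, (4S)-1-methyl-4-(prop-1-en-2-yl)cyclohex-1-ene | CC1=CC[C@H](CC1)C(C)=C | starting material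
2 | ozonide of the ring alkene of 1, 1-methyl-4-(prop-1-en-2-yl)-7,8,9-trioxabicyclo[4.2.1]nonane, C4 as in 1 | CC12CC[C@H](C(C)=C)CC(OO1)O2 | intermediate (not isolated)
3 | (S)-6-oxo-3-(prop-1-en-2-yl)heptanal | O=CC[C@H](CCC(C)=O)C(C)=C | intermediate
4 | (S)-7-hydroxy-5-(prop-1-en-2-yl)heptan-2-one | OCC[C@H](CCC(C)=O)C(C)=C | intermediate
5 | dilithium alkoxide and terminal enolate of 4 | [Li+].[Li+].[O-]CC[C@H](CCC([O-])=C)C(C)=C | intermediate (not isolated)
6 | Mannich base, (S)-1-(dimethylamino)-8-hydroxy-6-(prop-1-en-2-yl)octan-3-one | OCC[C@H](CCC(=O)CCN(C)C)C(C)=C | intermediate (not isolated)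
7 | N-methyl quaternary ammonium iodide of 6 | OCC[C@H](CCC(=O)CC[N+](C)(C)C)C(C)=C.[I-] | intermediate (not isolated)
8 | (S)-8-hydroxy-6-(prop-1-en-2-yl)oct-1-en-3-one | OCC[C@H](CCC(=O)C=C)C(C)=C | intermediate
9 | (S)-4-(2-hydroxyethyl)-3-methylcyclohex-2-en-1-one | OCC[C@@H]1CCC(=O)C=C1C | intermediate
10 | (S)-4-(2-hydroxyethyl)-3,3-dimethylcyclohexan-1-one | OCC[C@@H]1CCC(=O)CC1(C)C | intermediate
11 | 2-[(8S)-7,7-dimethyl-1,4-dioxaspiro[4.5]decan-8-yl]ethan-1-ol | OCC[C@@H]1CCC2(CC1(C)C)OCCO2 | intermediate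
12 | (8S)-8-(2-bromoethyl)-7,7-dimethyl-1,4-dioxaspiro[4.5]decane | BrCC[C@@H]1CCC2(CC1(C)C)OCCO2 | intermediate
13 | 3-methylbut-2-enal | CC(C)=CC=O | starting material
14 | Grignard reagent of 12, {2-[(8S)-7,7-dimethyl-1,4-dioxaspiro[4.5]decan-8-yl]ethyl}magnesium bromide | Br[Mg]CC[C@@H]1CCC2(CC1(C)C)OCCO2 | intermediate (not isolated)
15 | trimethylsilyl enol ether of 16 (E/Z) | C[Si](C)(C)OC=CC(C)(C)CC[C@@H]1CCC2(CC1(C)C)OCCO2 | intermediate (not isolated)
16 | 5-[(8R)-7,7-dimethyl-1,4-dioxaspiro[4.5]decan-8-yl]-3,3-dimethylpentanal | O=CCC(C)(C)CC[C@@H]1CCC2(CC1(C)C)OCCO2 | intermediate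
17 | methyl acetoacetate | COC(=O)CC(C)=O | starting material
18 | methyl 2-acetyl-7-[(8R)-7,7-dimethyl-1,4-dioxaspiro[4.5]decan-8-yl]-5,5-dimethylhept-2-enoate (E/Z) | COC(=O)C(=CCC(C)(C)CC[C@@H]1CCC2(CC1(C)C)OCCO2)C(C)=O | intermediate (not isolated)
19 | methyl 2-acetyl-7-[(8R)-7,7-dimethyl-1,4-dioxaspiro[4.5]decan-8-yl]-5,5-dimethylheptanoate (both C2 epimers) | COC(=O)C(CCC(C)(C)CC[C@@H]1CCC2(CC1(C)C)OCCO2)C(C)=O | intermediate
20 | methyl 2-diazo-7-[(8R)-7,7-dimethyl-1,4-dioxaspiro[4.5]decan-8-yl]-5,5-dimethylheptanoate | COC(=O)C(=[N+]=[N-])CCC(C)(C)CC[C@@H]1CCC2(CC1(C)C)OCCO2 | intermediate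
21 | methyl (1R,2S)-2-{[(8S)-7,7-dimethyl-1,4-dioxaspiro[4.5]decan-8-yl]methyl}-3,3-dimethylcyclopentane-1-carboxylate (trans) | COC(=O)[C@@H]1CCC(C)(C)[C@H]1C[C@@H]1CCC2(CC1(C)C)OCCO2 | intermediate
22 | (1R,2S)-2-{[(8S)-7,7-dimethyl-1,4-dioxaspiro[4.5]decan-8-yl]methyl}-3,3-dimethylcyclopentane-1-carboxylic acid | OC(=O)[C@@H]1CCC(C)(C)[C@H]1C[C@@H]1CCC2(CC1(C)C)OCCO2 | intermediate
23 | phenyl (1R,2S)-2-{[(8S)-7,7-dimethyl-1,4-dioxaspiro[4.5]decan-8-yl]methyl}-3,3-dimethylcyclopentane-1-carboxylate | O=C(Oc1ccccc1)[C@@H]1CCC(C)(C)[C@H]1C[C@@H]1CCC2(CC1(C)C)OCCO2 | intermediate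
24 | lithium enolate of 23 | [Li+].[O-]C(Oc1ccccc1)=C1CCC(C)(C)[C@H]1C[C@@H]1CCC2(CC1(C)C)OCCO2 | intermediate (not isolated)
25 | 1-(pentafluorophenyl) 1-phenyl (1R,2R)-2-{[(8S)-7,7-dimethyl-1,4-dioxaspiro[4.5]decan-8-yl]methyl}-3,3-dimethylcyclopentane-1,1-dicarboxylate (pentafluorophenyl ester trans to the C11 side chain) | O=C(Oc1c(F)c(F)c(F)c(F)c1F)[C@]1(C(=O)Oc2ccccc2)CCC(C)(C)[C@H]1C[C@@H]1CCC2(CC1(C)C)OCCO2 | intermediate
26 | 1-(pentafluorophenyl) 1-phenyl (1R,2R)-2-{[(1S)-2,2-dimethyl-4-oxocyclohexyl]methyl}-3,3-dimethylcyclopentane-1,1-dicarboxylate | O=C(Oc1c(F)c(F)c(F)c(F)c1F)[C@]1(C(=O)Oc2ccccc2)CCC(C)(C)[C@H]1C[C@@H]1CCC(=O)CC1(C)C | intermediate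
27 | bicyclic β-diketone phenyl ester: ring A ketone C9 with C5 bonded to the C4 ketone on C3; phenyl ester on C3 cis to C10; C5–H on the outer face; C3, C5, C7, C11 as in the target | O=C1[C@@H]2C[C@@H](C[C@@H]3C(C)(C)CC[C@@]3(C(=O)Oc4ccccc4)C2=O)C(C)(C)C1 | intermediate
28 | geranyl bromide, (2E)-1-bromo-3,7-dimethylocta-2,6-diene | CC(C)=CCC/C(C)=C/CBr | starting material
29 | 27 carrying the (2E)-3,7-dimethylocta-2,6-dienyl group at C5 | CC(C)=CCC/C(C)=C/C[C@@]12C[C@@H](C[C@@H]3C(C)(C)CC[C@@]3(C(=O)Oc3ccccc3)C1=O)C(C)(C)CC2=O | intermediate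
30 | cage trione: the target with H in place of the C1 benzoyl group | CC(C)=CCC/C(C)=C/C[C@@]12C[C@H]3C[C@@H]4C(C)(C)CC[C@]4(C1=O)C(=O)[C@@H](C2=O)C3(C)C | intermediate
31 | benzoyl chloride | O=C(Cl)c1ccccc1 | starting material
32 | C1 bridgehead lithium derivative of 30 | CC(C)=CCC/C(C)=C/C[C@@]12C[C@H]3C[C@@H]4C(C)(C)CC[C@]4(C1=O)C(=O)[C@@]([Li])(C2=O)C3(C)C | intermediate (not isolated)
33 | CNP0168637.1: C1-benzoyl, C5-geranyl, 8,8,12,12-tetramethyl cage 2,4,9-trione with the C3–C11-fused cyclopentane | CC(C)=CCC/C(C)=C/C[C@@]12C[C@H]3C[C@@H]4C(C)(C)CC[C@]4(C1=O)C(=O)[C@@](C(=O)c1ccccc1)(C2=O)C3(C)C | target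

Total step count: 19. Longest linear sequence: 19 steps, from (S)-limonene 1 to 33.

Steps most likely to fail

Step 11. The 1,2-hydride shift from C14 may outrun insertion into the hindered C11–H bond, the carbene may insert into a C12 methyl C–H bond, or the catalyst may fail to override the substrate and give the C11 epimer. The fallback sets out from aldehyde 16 and returns at 21; it keeps the C3–C11 insertion but uses a carbene with no hydrogen beside it. Roskamp homologation of 16 (methyl diazoacetate, SnCl2 cat., CH2Cl2) should give the β-keto ester methyl 7-[(8R)-7,7-dimethyl-1,4-dioxaspiro[4.5]decan-8-yl]-5,5-dimethyl-3-oxoheptanoate F1. Diazo transfer (p-ABSA, Et3N, MeCN) gives the α-diazo-β-keto ester F2. Its carbene has a carbonyl at C14, so no hydride can shift, and such carbenes are the best-precedented class for 1,5-insertion into unactivated methylene. Insertion is run with the Rh2(PTTL)4 enantiomer that sets the drawn C11 configuration, or with Rh2(OAc)4 and chromatographic separation of the C11 epimers, to give the cyclopentanone ester F3. The C14 carbonyl is then removed: NaH and PhNTf2 give the enol triflate F4, and Pd(OAc)2/PPh3/HCO2H/Et3N reduces it to the cyclopentene ester F5. Hydrogenation (H2, Pd/C) and NaOMe/MeOH equilibration return 21.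

Step 19. The twisted bridgehead C1–H may be deprotonated too slowly, or the short-lived carbanion may be captured unproductively while the acid chloride is consumed by the amide base. The fallback sets out from 30 and returns at 33; it forms the C1–carbon bond by aldol addition and adjusts the oxidation level afterwards. The bridgehead anion (LiTMP, THF, −78 °C) is trapped with benzaldehyde, a fast non-acylating electrophile, to give the bridgehead benzylic carbinol F7 as either carbinol epimer. Dess–Martin periodinane (CH2Cl2, rt) then oxidises F7 to 33.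

Step 18. Enolisation at C1 may be impeded by the flanking C8 gem-dimethyl group and the C5 geranyl group, or the strained non-enolisable trione may be reopened by phenoxide (retro-Claisen). The fallback sets out from 27 and returns at 30; it closes the cage before the geranyl group is present. Treatment of 27 with LDA (2.2 equiv, THF, −78 to 0 °C) forms the 1,3-diketone dianion, whose terminal carbon C1 is the more nucleophilic site and attacks the phenyl ester to give the geranyl-free cage trione F6. Bridgehead deprotonation of F6 at the less hindered C5–H (LiTMP, THF, −78 °C) and alkylation with geranyl bromide 28 then give 30.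

Further compounds

F1 | step 11 | methyl 7-[(8R)-7,7-dimethyl-1,4-dioxaspiro[4.5]decan-8-yl]-5,5-dimethyl-3-oxoheptanoate | COC(=O)CC(=O)CC(C)(C)CC[C@@H]1CCC2(CC1(C)C)OCCO2
F2 | step 11 | methyl 2-diazo-7-[(8R)-7,7-dimethyl-1,4-dioxaspiro[4.5]decan-8-yl]-5,5-dimethyl-3-oxoheptanoate | COC(=O)C(=[N+]=[N-])C(=O)CC(C)(C)CC[C@@H]1CCC2(CC1(C)C)OCCO2
F3 | step 11 | methyl 5-{[(8S)-7,7-dimethyl-1,4-dioxaspiro[4.5]decan-8-yl]methyl}-4,4-dimethyl-2-oxocyclopentane-1-carboxylate (trans, C11 as in 21) | COC(=O)[C@@H]1C(=O)CC(C)(C)[C@H]1C[C@@H]1CCC2(CC1(C)C)OCCO2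
F4 | step 11 | methyl 5-{[(8S)-7,7-dimethyl-1,4-dioxaspiro[4.5]decan-8-yl]methyl}-4,4-dimethyl-2-(trifluoromethylsulfonyloxy)cyclopent-1-ene-1-carboxylate | COC(=O)C1=C(OS(=O)(=O)C(F)(F)F)CC(C)(C)[C@H]1C[C@@H]1CCC2(CC1(C)C)OCCO2
F5 | step 11 | methyl 5-{[(8S)-7,7-dimethyl-1,4-dioxaspiro[4.5]decan-8-yl]methyl}-4,4-dimethylcyclopent-1-ene-1-carboxylate | COC(=O)C1=CCC(C)(C)[C@H]1C[C@@H]1CCC2(CC1(C)C)OCCO2
F6 | step 18 | cage trione with H at both C1 and C5 (30 lacking the geranyl group) | [C@@H]12C[C@H]3C[C@@H]4C(C)(C)CC[C@]4(C1=O)C(=O)[C@@H](C2=O)C3(C)C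
F7 | step 19 | 30 carrying a hydroxy(phenyl)methyl group at C1 (either carbinol epimer) | CC(C)=CCC/C(C)=C/C[C@@]12C[C@H]3C[C@@H]4C(C)(C)CC[C@]4(C1=O)C(=O)[C@@](C(O)c1ccccc1)(C2=O)C3(C)C
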